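**Plan**

1. Retrosynthetic cuts, in order: the C3–O angelate ester; the C3–C4 and O–C18 bonds (ring A read as an isoxazoline, i.e. a nitrile oxide on C3 adding to an isopropenyl group on C5); C2–C3 (nitroaldol); C12–C13 (coupling with a bromobutenolide); C8=C17; C9–C11; C10–C1; and the C7–C4 cyclobutane bond of a pinane precursor.
2. Enabling feature: in ring A, O3 and O18 are 1,3-related across the quaternary C4, which is the β-hydroxy ketone (isoxazoline) retron. Ring B, with C17 on C8 and C4/C18/C19 on C5, is a p-menthane hidden in (–)-verbenone, whose cyclobutane already carries C4, C18 and C19 on C5.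
3. Forward order: ring B comes from verbenone (vinyl cuprate addition/alkylation, C9 correction, cyclobutane fragmentation, methylenation). The butenolide is coupled on as a preformed ring. The vinyl group becomes the silyloxy nitro chain, and ring A is closed last by the nitrile oxide cycloaddition.
4. Helpers removed afterwards: the isoxazoline (N–O cleavage), the nitro group (consumed as the dipole) and two silyl ethers.
5. Stereochemistry: C5 from verbenone; C10 by cuprate addition anti to the gem-dimethyl bridge; C9 by kinetic protonation from the same face; C2 by a catalyst-controlled Henry reaction; C4 by the chair-like, trans-fused cycloaddition transition state; C3 by axial hydride delivery.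

Key step: step 11

Remark: labdane numbering is used for every compound (ring A = C1–C5, C10; ring B = C5–C10; C11–C16 side chain and butenolide with C15 carbonyl and C16 OCH2; C17 on C8; C18 = CH2OH carbon and C19 = methyl on C4; C20 on C10). In the pinane intermediates the gem-dimethyl carbon is C4.
Remark: in step 9 the antipode of the indabox ligand is taken that delivers the 2S carbinol; which antipode this is must be fixed by a trial run.

**Step 1**
Reactants: 1 (–)-verbenone; 2 vinylmagnesium bromide; 3 methyl bromoacetate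
Product: 6 methyl 2-(4-ethenyl-4,6,6-trimethyl-2-oxobicyclo[3.1.1]heptan-3-yl)acetate (ethenyl on C10 and acetate arm on C9 both anti to the gem-dimethyl bridge), via trimethylsilyl enol ether 4 (not isolated), via lithium enolate 5 (not isolated)
Conditions: 2, CuBr·SMe2 (10 mol %), TMSCl, THF, −78 °C; volatiles removed; MeLi, THF, 0 °C; then 3, DMPU, −78 → 0 °C
Reagents that add atoms: vinylmagnesium bromide 2, C=C[Mg]Br; methyl bromoacetate 3, COC(=O)CBr
Why: Copper-catalysed 1,4-addition of the vinyl Grignard reagent (TMSCl-accelerated) should take the enone face anti to the gem-dimethyl bridge and set the quaternary C10 (C20 syn to the bridge), and the lithium enolate regenerated from 4, which can only be the C8–C9 enolate because C7 is a bridgehead, should be C-alkylated by the α-bromo ester on the same open face (three-component conjugate addition–enolate alkylation).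

**Step 2**
Reactants: 6
Product: 8 methyl 2-(4-ethenyl-4,6,6-trimethyl-2-oxobicyclo[3.1.1]heptan-3-yl)acetate (acetate arm syn to the gem-dimethyl bridge; cis to C20 and trans to ethenyl), via lithium enolate 7 (not isolated)
Conditions: LiHMDS (1.1 equiv), THF, −78 → −20 °C; then AcOH, −78 °C
Reagents that add atoms: none
Why: LiHMDS should enolise the ketone in preference to the ester, and kinetic C-protonation of enolate 7 from the face anti to the gem-dimethyl bridge should push the acetate arm to the bridge side, i.e. cis to C20 and trans to the vinyl group as the target needs at C9 (deprotonation–kinetic protonation epimerisation).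

**Step 3**
Reactants: 8
Product: 11 methyl 2-[(1S,2R,3R)-2-ethenyl-2-methyl-6-oxo-3-(prop-1-en-2-yl)cyclohexyl]acetate, via iodo silyl enol ether 9 (not isolated), via dienyl silyl enol ether 10 (not isolated)
Conditions: TMSI, CH2Cl2, −40 → 0 °C; then DBU, 0 → 25 °C; then 1 M HCl, THF, 0 °C
Reagents that add atoms: none
Why: O-silylation by TMSI should trigger heterolysis of the strained C7–C4 cyclobutane bond α to the carbonyl (Lewis-acid-induced fragmentation known for nopinone-type cyclobutyl ketones) to give tertiary iodide 9 with the ketone masked as its C7=C8 silyl enol ether, so that the E2 elimination with DBU toward a methyl group (the C5 hydrogen is shielded by the quaternary C10) cannot epimerise C9, and dilute acid then releases the ketone.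

**Step 4**
Reactants: 11; 12 dibromomethane
Product: 13 methyl 2-[2-ethenyl-2-methyl-6-methylidene-3-(prop-1-en-2-yl)cyclohexyl]acetate (configuration as in 11)
Conditions: Zn, 12, TiCl4, THF/CH2Cl2, 0 → 25 °C
Reagents that add atoms: dibromomethane 12, BrCBr
Why: The non-basic Zn/CH2Br2/TiCl4 methylenation (Lombardo–Takai) should convert the hindered, epimerisable C8 ketone into the exocyclic C8=C17 alkene without touching C9 or the ester.

**Step 5**
Reactants: 13
Product: 14 2-[2-ethenyl-2-methyl-6-methylidene-3-(prop-1-en-2-yl)cyclohexyl]ethan-1-ol (configuration as in 11)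
Conditions: LiAlH4, Et2O, 0 °C
Reagents that add atoms: none
Why: LiAlH4 reduces the methyl ester to the primary alcohol (ester reduction); the three alkenes are inert.

**Step 6**
Reactants: 14; 15 iodine
Product: 16 1-ethenyl-2-(2-iodoethyl)-1-methyl-3-methylidene-6-(prop-1-en-2-yl)cyclohexane (configuration as in 11)
Conditions: PPh3, 15, imidazole, CH2Cl2, 0 → 25 °C
Reagents that add atoms: iodine 15, II
Why: Appel-type iodination turns the primary alcohol into the iodide by SN2 displacement of the oxyphosphonium group.

**Step 7**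
Reactants: 16; 17 4-bromofuran-2(5H)-one
Product: 20 4-{2-[2-ethenyl-2-methyl-6-methylidene-3-(prop-1-en-2-yl)cyclohexyl]ethyl}furan-2(5H)-one (configuration as in 11), via alkyllithium 18 (not isolated), via lithium borate 19 (not isolated)
Conditions: t-BuLi (2.1 equiv), Et2O, −78 °C; 9-MeO-9-BBN, THF, −78 → 25 °C; then 17, PdCl2(dppf) (5 mol %), AsPh3, K3PO4 (aq), DMF, 25 °C
Reagents that add atoms: 4-bromofuran-2(5H)-one 17, BrC1=CC(=O)OC1
Why: Lithium–iodine exchange at −78 °C (too cold for 5-exo carbolithiation onto the vinyl group), capture by 9-MeO-9-BBN and B-alkyl Suzuki–Miyaura coupling of borate 19 with the β-bromobutenolide should form C12–C13 and bring in the butenolide as a preformed ring.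

**Step 8**
Reactants: 20; 21 dioxygen
Product: 22 2-{1-methyl-3-methylidene-2-[2-(5-oxo-2,5-dihydrofuran-3-yl)ethyl]-6-(prop-1-en-2-yl)cyclohexyl}acetaldehyde (ring configuration unchanged)
Conditions: PdCl2(PhCN)2 (10 mol %), CuCl2·2H2O (10 mol %), AgNO2 (5 mol %), 21 (1 atm), t-BuOH/nitromethane 23 (15:1), 25 °C
Reagents that add atoms: dioxygen 21, O=O
Why: The nitrite-modified, aldehyde-selective Wacker-type oxidation is known to give anti-Markovnikov aldehydes from terminal alkenes on quaternary carbons, and the two 1,1-disubstituted alkenes and the butenolide are not substrates, so only the vinyl group should become the C1–C2 acetaldehyde arm.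

**Step 9**
Reactants: 22; 23 nitromethane
Product: 24 4-{2-[2-[(2S)-2-hydroxy-3-nitropropyl]-2-methyl-6-methylidene-3-(prop-1-en-2-yl)cyclohexyl]ethyl}furan-2(5H)-one
Conditions: 23 (10 equiv), Cu(OAc)2·H2O (5 mol %), indabox bis(oxazoline) ligand (5.5 mol %), EtOH, 25 °C
Reagents that add atoms: nitromethane 23, C[N+](=O)[O-]
Why: The copper–bis(oxazoline)-catalysed asymmetric Henry (nitroaldol) reaction adds C3 and should set the 2S carbinol under catalyst control, the ring stereocentres being insulated by the quaternary C10.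

**Step 10**
Reactants: 24; 25 tert-butyldimethylsilyl triflate
Product: 26 tert-butyldimethylsilyl ether of 24 at the C2 hydroxyl
Conditions: 25, 2,6-lutidine, CH2Cl2, −78 °C
Reagents that add atoms: tert-butyldimethylsilyl triflate 25, CC(C)(C)[Si](C)(C)OS(=O)(=O)C(F)(F)F
Why: Low-temperature silylation protects the C2 hydroxyl so that the nitro group can be dehydrated and the three oxygens of ring A stay differentiated (silyl ether formation).

**Step 11**
Reactants: 26
Product: 28 ring-A-closed isoxazoline (C3=N–O–C18H2–C4) of 2-O-TBS-labda-8(17),13-dien-15,16-olide with C19 axial and cis to C20, via nitrile oxide 27 (not isolated)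
Conditions: PhNCO (3 equiv), Et3N (0.2 equiv), benzene (0.005 M), 25 → 60 °C
Reagents that add atoms: none
Why: Dehydration of the primary nitro group by PhNCO/Et3N (Mukaiyama-type) generates nitrile oxide 27, whose C3≡N–O dipole adds in a concerted, suprafacial (3+2) fashion across the isopropenyl C4=C18 bond. The closest known reaction type is the intramolecular nitrile oxide–alkene cycloaddition of hept-6-enyl nitrile oxides bearing a 1,1-disubstituted alkene, which gives cyclohexane-fused isoxazolines with a quaternary ring-fusion carbon. Ring A closes in the 6-exo sense through the C3–C4 bond (dipole carbon to the internal alkene carbon), and the temporary five-membered isoxazoline closes at the same time through the O–C18 bond. C4 is the only new stereocentre: the equatorial C10–C1 and C5–C4 bonds of ring B force a trans-fused, chair-like ring A, and the nearly planar isoxazoline can only span C3 and an equatorial C18, so C19 is placed axial and cis to C20. The 2S silyloxy group lies equatorial in this chair, so the required C2 isomer cyclises through the unstrained transition state. The step needs site selectivity for the isopropenyl group and intra- over intermolecular reaction: a bridged closure onto C8=C17 would require the C1 chain axial (ring B flipped with three axial substituents), the butenolide alkene is electron-poor, trisubstituted and out of reach, and high dilution suppresses furoxan formation.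

**Step 12**
Reactants: 28; 29 water
Product: 31 2-(tert-butyldimethylsilyloxy)-18-hydroxy-3-oxolabda-8(17),13-dien-15,16-olide, via hydroxy imine 30 (not isolated)
Conditions: Mo(CO)6, MeCN/29 (15:1), 80 °C
Reagents that add atoms: water 29, O
Why: Mo(CO)6-mediated reductive N–O cleavage gives β-hydroxy imine 30, whose hydrolysis unmasks the C3 ketone and the C18 hydroxymethyl group (isoxazoline to β-hydroxy ketone) without reducing the alkenes or the butenolide.

**Step 13**
Reactants: 31; 32 tert-butyldimethylsilyl chloride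
Product: 33 2,18-bis(tert-butyldimethylsilyloxy)-3-oxolabda-8(17),13-dien-15,16-olide
Conditions: 32, imidazole, DMF, 25 °C
Reagents that add atoms: tert-butyldimethylsilyl chloride 32, CC(C)(C)[Si](C)(C)Cl
Why: Silylation of the neopentyl primary C18 hydroxyl leaves C3 as the only position that will carry a free hydroxyl after the reduction (silyl ether formation).

**Step 14**
Reactants: 33
Product: 34 2,18-bis(tert-butyldimethylsilyloxy)-3-hydroxylabda-8(17),13-dien-15,16-olide (3-OH equatorial and trans to the 2-silyloxy group)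
Conditions: NaBH4, CeCl3·7H2O, MeOH/THF, −40 → 0 °C
Reagents that add atoms: none
Why: Luche reduction should deliver hydride axially, from the face opposite the axial C19 and C20 methyls, to give the equatorial 3-hydroxyl, and it spares the butenolide.

**Step 15**
Reactants: 34; 35 angelic acid
Product: 37 3-angeloyloxy-2,18-bis(tert-butyldimethylsilyloxy)labda-8(17),13-dien-15,16-olide, via mixed anhydride 36 (not isolated)
Conditions: 35, 2,4,6-trichlorobenzoyl chloride, Et3N, toluene, 25 °C; then 34, 80 °C
Reagents that add atoms: angelic acid 35, C/C=C(/C)C(=O)O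
Why: Yamaguchi esterification through mixed anhydride 36 acylates the only free hydroxyl, and this protocol is known to transfer the angeloyl group without Z to E isomerisation.

**Step 16**
Reactants: 37
Product: 38 (2S,3S,4S,5S,9R,10S)-3-angeloyloxy-2,18-dihydroxylabda-8(17),13-dien-15,16-olide (CNP0335424.2)
Conditions: HF·pyridine, pyridine/THF, 0 → 25 °C
Reagents that add atoms: none
Why: HF·pyridine removes both TBS ethers under mildly acidic conditions that should avoid acyl migration and leave the angelate, the butenolide and the exocyclic alkene intact (fluoride desilylation).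

**Compound list**

1 | (–)-verbenone, (1S,5S)-4,6,6-trimethylbicyclo[3.1.1]hept-3-en-2-one | CC1=CC(=O)[C@H]2C[C@@H]1C2(C)C | starting material
2 | vinylmagnesium bromide | C=C[Mg]Br | starting material
3 | methyl bromoacetate | COC(=O)CBr | starting material
4 | [(4-ethenyl-4,6,6-trimethylbicyclo[3.1.1]hept-2-en-2-yl)oxy]trimethylsilane, ethenyl anti to the gem-dimethyl bridge | C[Si](C)(C)OC1=C[C@](C)(C=C)[C@@H]2C[C@H]1C2(C)C | intermediate
5 | lithium enolate corresponding to 4 | [Li+].[O-]C1=C[C@](C)(C=C)[C@@H]2C[C@H]1C2(C)C | intermediate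
6 | methyl 2-(4-ethenyl-4,6,6-trimethyl-2-oxobicyclo[3.1.1]heptan-3-yl)acetate, ethenyl and acetate arm both anti to the gem-dimethyl bridge (C9 epimer of 8) | O=C1[C@H]2C[C@H](C2(C)C)[C@@](C)(C=C)[C@H]1CC(=O)OC | intermediate
7 | lithium C8–C9 enolate of 6 | [Li+].[O-]C1=C(CC(=O)OC)[C@](C)(C=C)[C@@H]2C[C@H]1C2(C)C | intermediate
8 | methyl 2-(4-ethenyl-4,6,6-trimethyl-2-oxobicyclo[3.1.1]heptan-3-yl)acetate, acetate arm syn to the gem-dimethyl bridge (cis to C20, trans to ethenyl) | O=C1[C@H]2C[C@H](C2(C)C)[C@@](C)(C=C)[C@@H]1CC(=O)OC | intermediate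
9 | methyl 2-[2-ethenyl-3-(2-iodopropan-2-yl)-2-methyl-6-(trimethylsilyloxy)cyclohex-5-en-1-yl]acetate, ring configuration as in 11 | C[Si](C)(C)OC1=CC[C@H](C(C)(C)I)[C@@](C)(C=C)[C@@H]1CC(=O)OC | intermediate
10 | methyl 2-[2-ethenyl-2-methyl-3-(prop-1-en-2-yl)-6-(trimethylsilyloxy)cyclohex-5-en-1-yl]acetate, ring configuration as in 11 | C[Si](C)(C)OC1=CC[C@H](C(C)=C)[C@@](C)(C=C)[C@@H]1CC(=O)OC | intermediate
11 | methyl 2-[(1S,2R,3R)-2-ethenyl-2-methyl-6-oxo-3-(prop-1-en-2-yl)cyclohexyl]acetate (acetate arm cis to the methyl, trans to ethenyl; ethenyl trans to isopropenyl) | O=C1CC[C@H](C(C)=C)[C@@](C)(C=C)[C@@H]1CC(=O)OC | intermediate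
12 | dibromomethane | BrCBr | starting material
13 | methyl 2-[2-ethenyl-2-methyl-6-methylidene-3-(prop-1-en-2-yl)cyclohexyl]acetate, configuration as in 11 | C=C1CC[C@H](C(C)=C)[C@@](C)(C=C)[C@@H]1CC(=O)OC | intermediate
14 | 2-[2-ethenyl-2-methyl-6-methylidene-3-(prop-1-en-2-yl)cyclohexyl]ethan-1-ol, configuration as in 11 | C=C1CC[C@H](C(C)=C)[C@@](C)(C=C)[C@@H]1CCO | intermediate
15 | iodine | II | starting material
16 | 1-ethenyl-2-(2-iodoethyl)-1-methyl-3-methylidene-6-(prop-1-en-2-yl)cyclohexane, configuration as in 11 | C=C1CC[C@H](C(C)=C)[C@@](C)(C=C)[C@@H]1CCI | intermediate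
17 | 4-bromofuran-2(5H)-one | BrC1=CC(=O)OC1 | starting material
18 | primary alkyllithium from 16 | C=C1CC[C@H](C(C)=C)[C@@](C)(C=C)[C@@H]1CC[Li] | intermediate
19 | lithium B-alkyl-B-methoxy-9-borabicyclo[3.3.1]nonane borate from 18 | [Li+].C=C1CC[C@H](C(C)=C)[C@@](C)(C=C)[C@@H]1CC[B-]1(OC)C2CCCC1CCC2 | intermediate
20 | 4-{2-[2-ethenyl-2-methyl-6-methylidene-3-(prop-1-en-2-yl)cyclohexyl]ethyl}furan-2(5H)-one, configuration as in 11 | C=C1CC[C@H](C(C)=C)[C@@](C)(C=C)[C@@H]1CCC1=CC(=O)OC1 | intermediate
21 | dioxygen | O=O | starting material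
22 | 2-{1-methyl-3-methylidene-2-[2-(5-oxo-2,5-dihydrofuran-3-yl)ethyl]-6-(prop-1-en-2-yl)cyclohexyl}acetaldehyde | C=C1CC[C@H](C(C)=C)[C@@](C)(CC=O)[C@@H]1CCC1=CC(=O)OC1 | intermediate
23 | nitromethane | C[N+](=O)[O-] | starting material
24 | 4-{2-[2-[(2S)-2-hydroxy-3-nitropropyl]-2-methyl-6-methylidene-3-(prop-1-en-2-yl)cyclohexyl]ethyl}furan-2(5H)-one | C=C1CC[C@H](C(C)=C)[C@@](C)(C[C@H](O)C[N+](=O)[O-])[C@@H]1CCC1=CC(=O)OC1 | intermediate
25 | tert-butyldimethylsilyl triflate | CC(C)(C)[Si](C)(C)OS(=O)(=O)C(F)(F)F | starting material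
26 | C2 tert-butyldimethylsilyl ether of 24 | C=C1CC[C@H](C(C)=C)[C@@](C)(C[C@H](O[Si](C)(C)C(C)(C)C)C[N+](=O)[O-])[C@@H]1CCC1=CC(=O)OC1 | intermediate
27 | nitrile oxide from 26 (C3≡N–O) | C=C1CC[C@H](C(C)=C)[C@@](C)(C[C@H](O[Si](C)(C)C(C)(C)C)C#[N+][O-])[C@@H]1CCC1=CC(=O)OC1 | intermediate
28 | ring-A-closed isoxazoline (C3=N–O–C18H2–C4) of 2-O-TBS-labda-8(17),13-dien-15,16-olide, C19 axial and cis to C20 | C=C1CC[C@H]2[C@@](C)(C[C@H](O[Si](C)(C)C(C)(C)C)C3=NOC[C@@]32C)[C@@H]1CCC1=CC(=O)OC1 | intermediate
29 | water | O | starting material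
30 | 2-(tert-butyldimethylsilyloxy)-18-hydroxy-3-iminolabda-8(17),13-dien-15,16-olide | C=C1CC[C@H]2[C@@](C)(C[C@H](O[Si](C)(C)C(C)(C)C)C(=N)[C@]2(C)CO)[C@@H]1CCC1=CC(=O)OC1 | intermediate
31 | 2-(tert-butyldimethylsilyloxy)-18-hydroxy-3-oxolabda-8(17),13-dien-15,16-olide | C=C1CC[C@H]2[C@@](C)(C[C@H](O[Si](C)(C)C(C)(C)C)C(=O)[C@]2(C)CO)[C@@H]1CCC1=CC(=O)OC1 | intermediate
32 | tert-butyldimethylsilyl chloride | CC(C)(C)[Si](C)(C)Cl | starting material
33 | 2,18-bis(tert-butyldimethylsilyloxy)-3-oxolabda-8(17),13-dien-15,16-olide | C=C1CC[C@H]2[C@@](C)(C[C@H](O[Si](C)(C)C(C)(C)C)C(=O)[C@]2(C)CO[Si](C)(C)C(C)(C)C)[C@@H]1CCC1=CC(=O)OC1 | intermediate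
34 | 2,18-bis(tert-butyldimethylsilyloxy)-3-hydroxylabda-8(17),13-dien-15,16-olide, 3-OH equatorial and trans to 2-OTBS | C=C1CC[C@H]2[C@@](C)(C[C@H](O[Si](C)(C)C(C)(C)C)[C@@H](O)[C@]2(C)CO[Si](C)(C)C(C)(C)C)[C@@H]1CCC1=CC(=O)OC1 | intermediate
35 | angelic acid, (Z)-2-methylbut-2-enoic acid | C/C=C(/C)C(=O)O | starting material
36 | angelic 2,4,6-trichlorobenzoic anhydride | C/C=C(/C)C(=O)OC(=O)c1c(Cl)cc(Cl)cc1Cl | intermediate
37 | 3-angeloyloxy-2,18-bis(tert-butyldimethylsilyloxy)labda-8(17),13-dien-15,16-olide | C=C1CC[C@H]2[C@@](C)(C[C@H](O[Si](C)(C)C(C)(C)C)[C@@H](OC(=O)/C(C)=C\C)[C@]2(C)CO[Si](C)(C)C(C)(C)C)[C@@H]1CCC1=CC(=O)OC1 | intermediate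
38 | (2S,3S,4S,5S,9R,10S)-3-angeloyloxy-2,18-dihydroxylabda-8(17),13-dien-15,16-olide (CNP0335424.2) | C=C1CC[C@H]2[C@@](C)(C[C@H](O)[C@@H](OC(=O)/C(C)=C\C)[C@]2(C)CO)[C@@H]1CCC1=CC(=O)OC1 | target

**Totals**

Total step count: 16. Longest linear sequence: 16 steps (1 → 38).

**Steps most likely to fail**

Step 2. Enolisation of the hindered C9–H, which lies on the bridge side, may be slow and may be outrun by ester enolisation or enol-lactone formation, so that the C9 epimerisation stays incomplete. The fallback avoids any deprotonation at C9. It sets out from lithium enolate 5 (made as in step 1) and comes back at 8. Aldol addition of 5 to methyl glyoxylate (THF, −78 °C) should give the β-hydroxy ester aldol adduct F1. Mesylation and elimination (MsCl, Et3N, then DBU) should give the alkylidene keto ester F2. Conjugate hydride addition to C11 with LiBH(s-Bu)3 (THF, −78 °C) generates enolate 7 directly, and quenching with AcOH at −78 °C should protonate C9 anti to the bridge and return 8.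

Step 11. Nitrile oxide dimerisation or elimination of the silyloxy group may outrun a slow cycloaddition onto the hindered 1,1-disubstituted alkene. The fallback uses a different dipole that does not dimerise. It sets out from 26 and comes back at 28. TMSCl/Et3N (benzene, 25 → 50 °C) should convert 26 into the silyl nitronate F3, which should undergo the intramolecular silyl nitronate–alkene cycloaddition to the N-silyloxy isoxazolidine F4. Catalytic TsOH then eliminates trimethylsilanol to give isoxazoline 28.

Step 15. Acylation of the C3 hydroxyl, flanked by two silyloxy-bearing carbons, may be slow, and forcing conditions may isomerise the angelate to the tiglate. The fallback builds the Z-alkene on the ester instead of transferring it. It sets out from 34 and comes back at 37. Esterification with 2-[bis(2,2,2-trifluoroethoxy)phosphoryl]propanoic acid (DCC, DMAP, CH2Cl2) should give the phosphonate ester F5. Still–Gennari olefination with acetaldehyde (KHMDS, 18-crown-6, THF, −78 °C) should then give the Z-configured 2-methylbut-2-enoate 37.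

**Further compounds**

F1 | step 2 | methyl 2-(4-ethenyl-4,6,6-trimethyl-2-oxobicyclo[3.1.1]heptan-3-yl)-2-hydroxyacetate (aldol adduct; C9 and carbinol centres as formed) | O=C1[C@H]2C[C@H](C2(C)C)[C@@](C)(C=C)C1C(O)C(=O)OC
F2 | step 2 | methyl 2-(4-ethenyl-4,6,6-trimethyl-2-oxobicyclo[3.1.1]heptan-3-ylidene)acetate | O=C1[C@H]2C[C@H](C2(C)C)[C@@](C)(C=C)C1=CC(=O)OC
F3 | step 11 | trimethylsilyl nitronate of 26 | C=C1CC[C@H](C(C)=C)[C@@](C)(C[C@H](O[Si](C)(C)C(C)(C)C)C=[N+]([O-])O[Si](C)(C)C)[C@@H]1CCC1=CC(=O)OC1
F4 | step 11 | N-(trimethylsilyloxy)isoxazolidine cycloadduct (C3 configuration as formed) | C=C1CC[C@H]2[C@@](C)(C[C@H](O[Si](C)(C)C(C)(C)C)C3N(O[Si](C)(C)C)OC[C@@]32C)[C@@H]1CCC1=CC(=O)OC1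
F5 | step 15 | 3-O-{2-[bis(2,2,2-trifluoroethoxy)phosphoryl]propanoyl} derivative of 34 | C=C1CC[C@H]2[C@@](C)(C[C@H](O[Si](C)(C)C(C)(C)C)[C@@H](OC(=O)C(C)P(=O)(OCC(F)(F)F)OCC(F)(F)F)[C@]2(C)CO[Si](C)(C)C(C)(C)C)[C@@H]1CCC1=CC(=O)OC1
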